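## Structural features

Methylarzanol contains two six-membered rings: a fully substituted 2-methoxy-4H-pyran-4-one (6-ethyl, 5-methyl) and a hexasubstituted benzene, joined by one methylene between pyranone C3 and arene carbon C1'. The benzene is a phloroglucinol in which the hydroxylated carbons C2', C4' and C6' alternate with the carbon-substituted ones: C1' (methylene bridge), C3' (prenyl) and C5' (acetyl). There is no stereocentre in the target, so no stereocentres adjoin. The problem is regiochemical: three different carbon groups on a threefold-symmetric ring, and the methyl group on the correct pyranone oxygen (2-methoxy-4-pyranone, not 4-methoxy-2-pyranone). The prenyl alkene lies between two phenols and cyclises to a chroman under protic or strong Lewis acid; it also rules out hydrogenolysis and electrophilic halogen late in the route. The methoxypyranone is a vinylogous carbonate: its carbonyl oxygen is nucleophilic, and its methyl ether is cleaved by halide-bearing Lewis acids and threatened by hydroxide. The real difficulty is to avoid statistical C-substitution of a preformed phloroglucinol. The key step exploits the alternating O/C pattern: C2'(OH) maps onto a ketene carbonyl carbon, C3'(prenyl) and C4'(O) onto the two carbons of a siloxyalkyne, and C5'(H), C6'(O), C1'(CH2) onto C2, C3 and C4 of a 3-siloxycyclobutenone.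

## Logic of the disconnections

**26 ⇒ 24.** The bond cut is C5'–C(=O) of the aryl ketone. C5' is the only unsubstituted ring carbon of 24 and lies between two hydroxyls, so an acyl cation equivalent has one place to go. The cut removes the one substituent the ring-forming step cannot deliver. The forward step must acylate faster than acid closes the prenyl group onto a neighbouring hydroxyl, and must spare the pyranone methyl ether.

**24 ⇒ 23.** Two O–Si bonds are cut. No skeletal simplification results; the silyl ethers are the form in which the annulation delivers two of the three oxygens. Removing them first exposes the most nucleophilic form of the ring for the acylation. The forward step needs a buffered fluoride source so that the triol is not left as an oxidisable phenoxide.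

**23 ⇒ 14 + 18.** Ring bonds C2'–C3' and C4'–C5' are cut, and C1'–C2' is traced back to the C1–C4 bond of a four-membered ring. The benzene falls into a four-carbon and a two-carbon piece, each substituent already on its correct carbon, so nothing is placed on a preformed phloroglucinol. The forward step needs one orientation of alkyne addition to the ketene, and cyclisation of the ketene intermediates before they are lost.

**14 ⇒ 7 + 11 (through 12 and 13).** Cyclobutenone bonds C1–C2 and C3–C4 are cut, a ketene–ynol ether [2+2]. This separates the complete pyranone side chain, as a propanoic acid, from a two-carbon oxygenated alkyne. The forward step must generate ketene 13 beside a nucleophilic pyranone carbonyl under conditions that do not cleave the methyl ether, with 11 present in excess.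

**11 ⇒ 8 and 18 ⇒ 15.** In 11 the O–Si and C–O bonds are cut back to an acetylide. In 18 the O–Si bond and one alkyne carbon are removed, leading to ester 15 through ynolate 17. Both alkynes then come from stock two- and six-carbon materials in one operation each. The demand is O-silylation of an ynolate by a bulky silyl group, and for 15 addition of the carbenoid in preference to enolisation.

**7 ⇒ 6 ⇒ 5.** The O–CH2Ph bond of the ester and then the O–CH3 bond of the pyranone are cut. The benzyl ester lets the acid be freed without hydroxide. Methylation at the stage of 5 is done while the molecule has no other nucleophilic oxygen. The demand is methylation on the lactone carbonyl oxygen and not on the 4-hydroxyl.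

**5 ⇒ 3 + 4.** The C3–CH2 bond is cut (conjugate addition). C3 is the only free nucleophilic carbon of 3, so the three-carbon acid chain is attached without regiochemical ambiguity.

**3 ⇒ 1 + 2.** Pyranone bonds C4–C5 and O1–C2 are cut, giving a symmetrical ketone and a malonyl unit. The ketone's symmetry removes any regiochemical question.

## Other disconnections considered

**Alternative 1:** The cut runs through the bridge and the arene. Fluoride would release 3,5-bis(benzyloxy)benzyne A1 in N,N-dimethylformamide A2. The aryne would add to the formamide C=O and open to an ortho-quinone methide iminium, which C3 of 3 would capture to give the aminobenzyl pyranone A3 (racemic at the bridging carbon).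
- In favour: three bonds (aryl–O, aryl–C, C–C3) form in one operation at ambient temperature from 3, the same pyranone the chosen route uses. In convergence and mildness of the key step this alternative is the better of the two.
- Against: A3 carries a dimethylamino group on the bridge that must be removed reductively. Its benzyl ethers cannot be hydrogenolysed once a prenyl group is present, so both prenyl and acetyl would have to be placed on a free phloroglucinol afterwards. The pyranone would still need O-methylation on the correct oxygen, now with an amine or free phenols present.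
- Comparison: on structure, it solves the bridge but leaves the ring substitution pattern to classical electrophilic substitution, which the chosen plan fixes by mechanism. On mechanism, it is polar and regiocontrolled by the alkoxy group of A1, equal in reliability to the pericyclic cascade. On step economy, the short front end is offset by a longer tail, so no gain is expected overall.

**Alternative 2:** The cut is in the pyranone (C4–C5 and O1–C2). The malonyl unit is carried as the 3-chlorocarbonyl dihydrocoumarin A4. A4 would C-acylate the silyl enol ether A5 of 1, and the new enol oxygen would open the lactone to close the hydroxypyranone A6 and free the phenol.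
- In favour: the acetyl group is on the arene from the start, so no late acylation beside a prenyl group is needed; on this point the alternative is better than the chosen plan. The ring closure is the same ketone-plus-malonyl logic as step 1 and equal in reliability. The acetates and the chelated phenol of A6 leave the lactone carbonyl as the most nucleophilic oxygen for the later methylation.
- Against: the prenyl group would have to be introduced last by C-alkylation of an acylphloroglucinol after acetate removal. Only one ring carbon is free, so regiocontrol equals that of the chosen plan, but O-alkylation and over-alkylation make this a characteristically inefficient step. The acid chloride A4 must also be formed and used in the presence of aryl acetates and an aryl ketone.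
- Comparison: on structure, it trades the late acetylation of the chosen plan for a late prenylation. On mechanism, it is entirely polar with no new reaction class. On step economy it is comparable, at about ten steps.

**Alternative 3:** The cut is again in the pyranone (C3–C4 and O1–C2). Heating the dioxinone A7 would release acetone and the acylketene A8. A8 would add as a four-atom heterodiene to the ketene acetal A9 and lose methanol to give the methoxypyranone A10.
- In favour: the 2-methoxy-4-pyranone is formed with the methyl group already on the correct oxygen; on this point the alternative is better than the chosen plan, which depends on a selective methylation in step 3. The conditions are neutral and thermal, equal to those of the benzannulation.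
- Against: A9 is a substituted ketene acetal that is awkward to prepare and hydrolytically fragile. A10 is a tribenzyl ether with two equivalent free ring carbons; after hydrogenolysis (necessarily before prenylation) one acetyl and one prenyl group would have to be introduced on a free phloroglucinol, which is statistical.
- Comparison: on structure, it solves the pyranone and leaves the arene unsolved, the reverse of the chosen plan. On mechanism, both are ketene pericyclic chemistry of similar standing. On step economy, a short key sequence is followed by a long, low-selectivity endgame.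

Key step: step 8

Remark: the two key-step partners and the annulation product were checked atom by atom against the cascade and are mutually consistent, so no structural correction is needed. The target has no stereocentre; 14 and the sp3 intermediates of the cascade are racemic.

Remark: a benzyl ester is used for the acrylate so the acid can be freed by hydrogenolysis. (Triisopropylsilyloxy)ethyne is not assumed to be a stock chemical and is made in step 5.

## Route

Step 1
Reactants: 1 3-pentanone; 2 malonyl dichloride
Product: 3 6-ethyl-4-hydroxy-5-methyl-2H-pyran-2-one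
Conditions: CH2Cl2, 0 °C → rt; extraction into aq. NaHCO3, then acidification
Reagents that add atoms: none
Why: Known ketone/malonyl dichloride pyranone synthesis: the ketone enol is C-acylated by one acyl chloride and the resulting enol oxygen closes the lactone on the second. The symmetrical ketone allows only one product.

Step 2
Reactants: 3 6-ethyl-4-hydroxy-5-methyl-2H-pyran-2-one; 4 benzyl acrylate
Product: 5 benzyl 3-(6-ethyl-4-hydroxy-5-methyl-2-oxo-2H-pyran-3-yl)propanoate
Conditions: DBU (0.2 equiv), MeCN, 50 °C
Reagents that add atoms: none
Why: Base-catalysed Michael addition of a cyclic vinylogous acid to an acrylate. C3 is the only unsubstituted nucleophilic carbon of 3 (C5 carries the methyl group), and one equivalent of acceptor at moderate temperature should hold the reaction at mono-addition.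

Step 3
Reactants: 5 benzyl 3-(6-ethyl-4-hydroxy-5-methyl-2-oxo-2H-pyran-3-yl)propanoate
Product: 6 benzyl 3-(6-ethyl-2-methoxy-5-methyl-4-oxo-4H-pyran-3-yl)propanoate
Conditions: MeOTf, CH2Cl2, 0 °C → rt; aq. NaHCO3
Reagents that add atoms: methyl trifluoromethanesulfonate, COS(=O)(=O)C(F)(F)F
Why: A hard methylating agent alkylates the neutral hydroxypyranone at its most nucleophilic site, the lactone carbonyl oxygen, and loss of the hydroxyl proton on work-up leaves the 2-methoxy-4-pyranone. This is the established regiocontrol for α-methoxy-γ-pyranones, whereas methylation of the anion would favour the 4-methoxy-2-pyranone; the ester carbonyl is too weak a nucleophile to compete.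

Step 4
Reactants: 6 benzyl 3-(6-ethyl-2-methoxy-5-methyl-4-oxo-4H-pyran-3-yl)propanoate
Product: 7 3-(6-ethyl-2-methoxy-5-methyl-4-oxo-4H-pyran-3-yl)propanoic acid
Conditions: H2 (1 atm), Pd/C, EtOAc, rt
Reagents that add atoms: none
Why: Hydrogenolysis of a benzyl ester under neutral conditions, which keeps hydroxide away from the vinylogous carbonate. The tetrasubstituted pyranone double bonds should not be reduced at atmospheric pressure.

Step 5
Reactants: 8 acetylene
Product: 11 (triisopropylsilyloxy)ethyne, via lithium acetylide 9 (not isolated), via lithium ethynolate 10 (not isolated)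
Conditions: n-BuLi, THF, −78 °C; t-BuOOLi (from t-BuOOH and LiN(SiMe3)2), −78 → −40 °C; i-Pr3SiOTf, −78 °C; used cold and at once
Reagents that add atoms: tert-butyl hydroperoxide, CC(C)(C)OO; triisopropylsilyl trifluoromethanesulfonate, CC(C)[Si](C(C)C)(C(C)C)OS(=O)(=O)C(F)(F)F
Why: Oxidation of a lithium acetylide to the ynolate by lithium tert-butyl peroxide, then O-silylation with a bulky silyl triflate, is the standard route from terminal alkynes to siloxyalkynes, applied here to the parent acetylide. The triisopropylsilyl group is chosen because its bulk retards oxygen-to-carbon silyl migration.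

Step 6
Reactants: 7 3-(6-ethyl-2-methoxy-5-methyl-4-oxo-4H-pyran-3-yl)propanoic acid; 11 (triisopropylsilyloxy)ethyne
Product: 14 4-[(6-ethyl-2-methoxy-5-methyl-4-oxo-4H-pyran-3-yl)methyl]-3-(triisopropylsilyloxy)cyclobut-2-en-1-one (racemic), via acid chloride 12 (not isolated), via aldoketene 13 (not isolated)
Conditions: Me2C=C(Cl)NMe2, CH2Cl2, 0 °C; then slow addition to 11 (2 equiv), Et3N, CH2Cl2, 0 °C → rt
Reagents that add atoms: none
Why: The chloroenamine converts the acid into 12 under neutral conditions, avoiding oxalyl chloride, which would attack the pyranone carbonyl; 12 is consumed at once so that chloride has little time to demethylate the pyranone. Triethylamine dehydrochlorinates 12 to ketene 13, which undergoes the known ketene–ynol ether [2+2]: the unsubstituted alkyne carbon bonds to the ketene carbonyl carbon, placing the side chain at C4 and the siloxy group at C3. The C4 stereocentre is formed racemic and is destroyed in step 8.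

Step 7
Reactants: 15 ethyl 4-methylpent-3-enoate
Product: 18 5-methyl-1-(triisopropylsilyloxy)hex-4-en-1-yne, via dibromoenolate 16 (not isolated), via lithium ynolate 17 (not isolated)
Conditions: CH2Br2, lithium 2,2,6,6-tetramethylpiperidide, THF, −78 °C; 15; LiN(SiMe3)2; n-BuLi, −78 °C → rt; i-Pr3SiOTf, −78 → 0 °C
Reagents that add atoms: dibromomethane, BrCBr; triisopropylsilyl trifluoromethanesulfonate, CC(C)[Si](C(C)C)(C(C)C)OS(=O)(=O)C(F)(F)F
Why: Kowalski ester homologation stopped at the ynolate: dibromomethyllithium adds to the ester, enolate 16 undergoes bromine–lithium exchange and 1,2-shift of the prenyl-bearing carbon to ynolate 17, and the bulky silyl triflate silylates oxygen. The prenyl group thereby ends on the alkyne carbon remote from oxygen.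

Step 8
Reactants: 14 4-[(6-ethyl-2-methoxy-5-methyl-4-oxo-4H-pyran-3-yl)methyl]-3-(triisopropylsilyloxy)cyclobut-2-en-1-one; 18 5-methyl-1-(triisopropylsilyloxy)hex-4-en-1-yne
Product: 23 6-ethyl-3-[2-hydroxy-3-(3-methylbut-2-enyl)-4,6-bis(triisopropylsilyloxy)benzyl]-2-methoxy-5-methyl-4H-pyran-4-one, via vinylketene 19 (not isolated), via vinylcyclobutenone 20 (not isolated), via dienylketene 21 (not isolated), via cyclohexadienone 22 (not isolated)
Conditions: 18 (1.3 equiv), degassed toluene, sealed tube, 80 → 110 °C
Reagents that add atoms: none
Why: Heating opens 14 by conrotatory 4π electrocyclic cleavage of the C1–C4 bond to vinylketene 19, the side chain turning outward. The polarised ynol ether 18 then adds across the ketene C=C in a [2+2]: its prenyl-bearing carbon, the nucleophilic end, bonds to the ketene carbonyl carbon and its siloxy-bearing carbon to the ketene CH, giving 20. A second 4π opening converts 20 into dienylketene 21; this opening is reversible and only the rotamer with the siloxyvinyl group cis to the ketene can proceed. The benzene ring closes by thermal disrotatory 6π electrocyclisation between the ketene carbon and the terminus bearing the pyranonylmethyl group to give 22, and enolisation gives phenol 23. The closest known reaction is the Danheiser benzannulation of cyclobutenones with siloxyalkynes to resorcinol monosilyl ethers; the 3-siloxy group on the four-membered ring is the extension that makes the product a phloroglucinol. No stereocentre survives: the sp3 centres of 14, 20 and 22 are racemic and are erased on aromatisation. The selectivity needed is the orientation of the [2+2], secured by the oxygen-induced polarisation of 18, and tolerance of the pyranone and the prenyl alkene, secured by neutral reagent-free conditions. A small excess of 18, and the hindered position of the new hydroxyl between two carbon substituents, should limit loss of ketene by dimerisation or by acylation of the product.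

Step 9
Reactants: 23 6-ethyl-3-[2-hydroxy-3-(3-methylbut-2-enyl)-4,6-bis(triisopropylsilyloxy)benzyl]-2-methoxy-5-methyl-4H-pyran-4-one
Product: 24 6-ethyl-2-methoxy-5-methyl-3-[2,4,6-trihydroxy-3-(3-methylbut-2-enyl)benzyl]-4H-pyran-4-one
Conditions: Bu4NF, AcOH, THF, 0 °C; work-up under argon
Reagents that add atoms: none
Why: Fluoride cleavage of aryl silyl ethers, buffered with acetic acid so the electron-rich triol is not left as an oxidisable phenoxide. The prenyl group and the methoxypyranone are inert to buffered fluoride.

Step 10
Reactants: 24 6-ethyl-2-methoxy-5-methyl-3-[2,4,6-trihydroxy-3-(3-methylbut-2-enyl)benzyl]-4H-pyran-4-one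
Product: 26 methylarzanol (3-[3-acetyl-2,4,6-trihydroxy-5-(3-methylbut-2-enyl)benzyl]-6-ethyl-2-methoxy-5-methyl-4H-pyran-4-one), via difluoroboron chelate 25 (not isolated)
Conditions: Ac2O (1.2 equiv), BF3·OEt2, CH2Cl2–1,4-dioxane, −20 → 0 °C; then NaOAc, MeOH–H2O, rt
Reagents that add atoms: acetic anhydride, CC(=O)OC(C)=O
Why: Friedel–Crafts C-acylation of a phloroglucinol at its only free ring carbon, which lies between two hydroxyls and should react at low temperature. Boron trifluoride carries no nucleophilic halide that could cleave the pyranone methyl ether, and the ether co-solvent tempers the protic acidity that would cyclise the prenyl group. The work-up hydrolyses chelate 25 and any aryl acetate.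

## Compound list

1 | 3-pentanone | CCC(=O)CC | starting material
2 | malonyl dichloride | O=C(Cl)CC(=O)Cl | starting material
3 | 6-ethyl-4-hydroxy-5-methyl-2H-pyran-2-one | CCc1oc(=O)cc(O)c1C | intermediate
4 | benzyl acrylate | C=CC(=O)OCc1ccccc1 | starting material
5 | benzyl 3-(6-ethyl-4-hydroxy-5-methyl-2-oxo-2H-pyran-3-yl)propanoate | CCc1oc(=O)c(CCC(=O)OCc2ccccc2)c(O)c1C | intermediate
6 | benzyl 3-(6-ethyl-2-methoxy-5-methyl-4-oxo-4H-pyran-3-yl)propanoate | CCc1oc(OC)c(CCC(=O)OCc2ccccc2)c(=O)c1C | intermediate
7 | 3-(6-ethyl-2-methoxy-5-methyl-4-oxo-4H-pyran-3-yl)propanoic acid | CCc1oc(OC)c(CCC(=O)O)c(=O)c1C | intermediate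
8 | acetylene | C#C | starting material
9 | lithium acetylide | [Li]C#C | intermediate
10 | lithium ethynolate | [Li+].[O-]C#C | intermediate
11 | (triisopropylsilyloxy)ethyne | C#CO[Si](C(C)C)(C(C)C)C(C)C | intermediate
12 | 3-(6-ethyl-2-methoxy-5-methyl-4-oxo-4H-pyran-3-yl)propanoyl chloride | CCc1oc(OC)c(CCC(=O)Cl)c(=O)c1C | intermediate
13 | 3-(6-ethyl-2-methoxy-5-methyl-4-oxo-4H-pyran-3-yl)prop-1-en-1-one (aldoketene) | CCc1oc(OC)c(CC=C=O)c(=O)c1C | intermediate
14 | 4-[(6-ethyl-2-methoxy-5-methyl-4-oxo-4H-pyran-3-yl)methyl]-3-(triisopropylsilyloxy)cyclobut-2-en-1-one (racemic) | O=C1C=C(O[Si](C(C)C)(C(C)C)C(C)C)C1Cc1c(OC)oc(CC)c(C)c1=O | intermediate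
15 | ethyl 4-methylpent-3-enoate | CCOC(=O)CC=C(C)C | starting material
16 | lithium 1,1-dibromo-5-methylhexa-1,4-dien-2-olate | [Li+].[O-]C(=C(Br)Br)CC=C(C)C | intermediate
17 | lithium 5-methylhex-4-en-1-yn-1-olate | [Li+].[O-]C#CCC=C(C)C | intermediate
18 | 5-methyl-1-(triisopropylsilyloxy)hex-4-en-1-yne | CC(C)=CCC#CO[Si](C(C)C)(C(C)C)C(C)C | intermediate
19 | (3Z)-5-(6-ethyl-2-methoxy-5-methyl-4-oxo-4H-pyran-3-yl)-3-(triisopropylsilyloxy)penta-1,3-dien-1-one (vinylketene) | O=C=C/C(O[Si](C(C)C)(C(C)C)C(C)C)=C/Cc1c(OC)oc(CC)c(C)c1=O | intermediate
20 | 4-[(1Z)-3-(6-ethyl-2-methoxy-5-methyl-4-oxo-4H-pyran-3-yl)-1-(triisopropylsilyloxy)prop-1-enyl]-2-(3-methylbut-2-enyl)-3-(triisopropylsilyloxy)cyclobut-2-en-1-one (racemic) | O=C1C(CC=C(C)C)=C(O[Si](C(C)C)(C(C)C)C(C)C)C1/C(O[Si](C(C)C)(C(C)C)C(C)C)=C/Cc1c(OC)oc(CC)c(C)c1=O | intermediate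
21 | (3E,5Z)-7-(6-ethyl-2-methoxy-5-methyl-4-oxo-4H-pyran-3-yl)-2-(3-methylbut-2-enyl)-3,5-bis(triisopropylsilyloxy)hepta-1,3,5-trien-1-one (dienylketene) | O=C=C(CC=C(C)C)/C(O[Si](C(C)C)(C(C)C)C(C)C)=C\C(O[Si](C(C)C)(C(C)C)C(C)C)=C\Cc1c(OC)oc(CC)c(C)c1=O | intermediate
22 | 6-[(6-ethyl-2-methoxy-5-methyl-4-oxo-4H-pyran-3-yl)methyl]-2-(3-methylbut-2-enyl)-3,5-bis(triisopropylsilyloxy)cyclohexa-2,4-dien-1-one (racemic) | O=C1C(CC=C(C)C)=C(O[Si](C(C)C)(C(C)C)C(C)C)C=C(O[Si](C(C)C)(C(C)C)C(C)C)C1Cc1c(OC)oc(CC)c(C)c1=O | intermediate
23 | 6-ethyl-3-[2-hydroxy-3-(3-methylbut-2-enyl)-4,6-bis(triisopropylsilyloxy)benzyl]-2-methoxy-5-methyl-4H-pyran-4-one | CCc1oc(OC)c(Cc2c(O)c(CC=C(C)C)c(O[Si](C(C)C)(C(C)C)C(C)C)cc2O[Si](C(C)C)(C(C)C)C(C)C)c(=O)c1C | intermediate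
24 | 6-ethyl-2-methoxy-5-methyl-3-[2,4,6-trihydroxy-3-(3-methylbut-2-enyl)benzyl]-4H-pyran-4-one | CCc1oc(OC)c(Cc2c(O)c(CC=C(C)C)c(O)cc2O)c(=O)c1C | intermediate
25 | difluoroboron chelate of 26 (boron bound to the acetyl oxygen and to the oxygen at C6' of the benzyl ring) | CC1=[O+][B-](F)(F)Oc2c1c(O)c(CC=C(C)C)c(O)c2Cc1c(OC)oc(CC)c(C)c1=O | intermediate
26 | methylarzanol, 3-[3-acetyl-2,4,6-trihydroxy-5-(3-methylbut-2-enyl)benzyl]-6-ethyl-2-methoxy-5-methyl-4H-pyran-4-one | CCc1oc(OC)c(Cc2c(O)c(CC=C(C)C)c(O)c(C(C)=O)c2O)c(=O)c1C | target

## Step count and least certain steps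

Total step count: 10. Longest linear sequence: 8 (steps 1, 2, 3, 4, 6, 8, 9, 10); steps 5 and 7 are one-step branches.

**Step 8 (key step).** The siloxy donor at C3 stabilises the cyclobutenone, so ring opening may need more heat than simple cyclobutenones do. At that temperature the ketene intermediates may be lost by self-condensation, by acylation of the newly formed phenol, or by inward rotation of the side chain followed by a 1,5-hydrogen shift. Oxygen-to-carbon silyl migration in 18 may also compete. The fallback replaces the substituted vinylketene by one with a free CH2 terminus, the substitution type with the broadest precedent, which has no hydrogen placed for the 1,5-shift. It sets out from 14. Desilylation (Bu4NF, AcOH, THF, 0 °C) should give 2-[(6-ethyl-2-methoxy-5-methyl-4-oxo-4H-pyran-3-yl)methyl]cyclobutane-1,3-dione F1. Re-silylation of its enol (i-Pr3SiOTf, Et3N, CH2Cl2) should favour the more substituted enol ether, 2-[(6-ethyl-2-methoxy-5-methyl-4-oxo-4H-pyran-3-yl)methyl]-3-(triisopropylsilyloxy)cyclobut-2-en-1-one F2. Heating F2 with 18 in toluene should give the isomeric phenol 6-ethyl-3-[4-hydroxy-3-(3-methylbut-2-enyl)-2,6-bis(triisopropylsilyloxy)benzyl]-2-methoxy-5-methyl-4H-pyran-4-one F3. Buffered fluoride then returns the route to 24, because the three carbon positions of a phloroglucinol are equivalent once both silyl groups are gone.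

**Step 10.** Acid-triggered cyclisation of the prenyl group onto a neighbouring hydroxyl, or acid-induced cleavage at the benzylic methylene, may compete with C-acylation, because the acylation liberates a strong protic acid in the presence of an alkene flanked by two phenols. The fallback avoids acid. It sets out from 24. Iodination at the free ring carbon (iodine, NaHCO3, THF–H2O, 0 °C; the phenoxide ring should outpace the alkene) would give 6-ethyl-3-[2,4,6-trihydroxy-3-iodo-5-(3-methylbut-2-enyl)benzyl]-2-methoxy-5-methyl-4H-pyran-4-one F4. Heck arylation of butyl vinyl ether at its oxygen-bearing carbon (Pd(OAc)2, 1,3-bis(diphenylphosphino)propane, Et3N, DMSO, 80 °C) would give 3-[3-(1-butoxyvinyl)-2,4,6-trihydroxy-5-(3-methylbut-2-enyl)benzyl]-6-ethyl-2-methoxy-5-methyl-4H-pyran-4-one F5. Brief hydrolysis (dilute HCl, THF, 0 °C) would return to the route at 26.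

**Step 5.** Monolithium acetylide may disproportionate when warmed for the oxidation, and the unhindered ynol silyl ether may undergo oxygen-to-carbon silyl migration to a silylketene before it is used. The fallback avoids 11. It sets out from 7, which is converted into ketene 13 as in step 6 and trapped with commercial ethoxyacetylene to give 3-ethoxy-4-[(6-ethyl-2-methoxy-5-methyl-4-oxo-4H-pyran-3-yl)methyl]cyclobut-2-en-1-one (racemic) F6. Hydrolysis of the vinylogous ester (dilute HCl, THF, 0 °C) gives 2-[(6-ethyl-2-methoxy-5-methyl-4-oxo-4H-pyran-3-yl)methyl]cyclobutane-1,3-dione F1. Silylation (i-Pr3SiOTf, Et3N) gives 14 together with its regioisomer 2-[(6-ethyl-2-methoxy-5-methyl-4-oxo-4H-pyran-3-yl)methyl]-3-(triisopropylsilyloxy)cyclobut-2-en-1-one F2. The fallback returns to the route at 14. The accompanying F2 need not be separated, since it passes through step 8 to 6-ethyl-3-[4-hydroxy-3-(3-methylbut-2-enyl)-2,6-bis(triisopropylsilyloxy)benzyl]-2-methoxy-5-methyl-4H-pyran-4-one F3 and meets the route again at 24.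

**Step 7.** The α-methylene of 15 is activated by both the ester and the alkene, so proton abstraction by the carbenoid or the amide base may compete with addition to the carbonyl. The skipped enyne unit may also isomerise under the strongly basic conditions. The fallback builds the alkyne by substitution and makes the ynolate by oxidation instead of rearrangement. It sets out from 8. Ethylmagnesium bromide in THF gives ethynylmagnesium bromide F7. CuCl-catalysed coupling with prenyl bromide gives 5-methylhex-4-en-1-yne F8. Deprotonation with LiN(SiMe3)2 and oxidation with lithium tert-butyl peroxide (THF, −78 → 0 °C) returns to the route at ynolate 17, which is silylated to 18 as in step 7.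

## Further compounds

F1 | step 8 | 2-[(6-ethyl-2-methoxy-5-methyl-4-oxo-4H-pyran-3-yl)methyl]cyclobutane-1,3-dione | O=C1CC(=O)C1Cc1c(OC)oc(CC)c(C)c1=O
F2 | step 8 | 2-[(6-ethyl-2-methoxy-5-methyl-4-oxo-4H-pyran-3-yl)methyl]-3-(triisopropylsilyloxy)cyclobut-2-en-1-one | O=C1CC(O[Si](C(C)C)(C(C)C)C(C)C)=C1Cc1c(OC)oc(CC)c(C)c1=O
F3 | step 8 | 6-ethyl-3-[4-hydroxy-3-(3-methylbut-2-enyl)-2,6-bis(triisopropylsilyloxy)benzyl]-2-methoxy-5-methyl-4H-pyran-4-one | CCc1oc(OC)c(Cc2c(O[Si](C(C)C)(C(C)C)C(C)C)cc(O)c(CC=C(C)C)c2O[Si](C(C)C)(C(C)C)C(C)C)c(=O)c1C
F4 | step 10 | 6-ethyl-3-[2,4,6-trihydroxy-3-iodo-5-(3-methylbut-2-enyl)benzyl]-2-methoxy-5-methyl-4H-pyran-4-one | CCc1oc(OC)c(Cc2c(O)c(CC=C(C)C)c(O)c(I)c2O)c(=O)c1C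
F5 | step 10 | 3-[3-(1-butoxyvinyl)-2,4,6-trihydroxy-5-(3-methylbut-2-enyl)benzyl]-6-ethyl-2-methoxy-5-methyl-4H-pyran-4-one | CCc1oc(OC)c(Cc2c(O)c(CC=C(C)C)c(O)c(C(=C)OCCCC)c2O)c(=O)c1C
F6 | step 5 | 3-ethoxy-4-[(6-ethyl-2-methoxy-5-methyl-4-oxo-4H-pyran-3-yl)methyl]cyclobut-2-en-1-one (racemic) | O=C1C=C(OCC)C1Cc1c(OC)oc(CC)c(C)c1=O
F7 | step 7 | ethynylmagnesium bromide | C#C[Mg]Br
F8 | step 7 | 5-methylhex-4-en-1-yne | C#CCC=C(C)C
A1 | alternative 1 | 3,5-bis(benzyloxy)benzyne | C1#CC(OCc2ccccc2)=CC(OCc2ccccc2)=C1
A2 | alternative 1 | N,N-dimethylformamide | CN(C)C=O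
A3 | alternative 1 | 3-{[2,4-bis(benzyloxy)-6-hydroxyphenyl](dimethylamino)methyl}-6-ethyl-4-hydroxy-5-methyl-2H-pyran-2-one (racemic) | CCc1oc(=O)c(C(N(C)C)c2c(O)cc(OCc3ccccc3)cc2OCc2ccccc2)c(O)c1C
A4 | alternative 2 | 8-acetyl-5,7-diacetoxy-2-oxochromane-3-carbonyl chloride (racemic) | CC(=O)c1c(OC(C)=O)cc(OC(C)=O)c2CC(C(=O)Cl)C(=O)Oc12
A5 | alternative 2 | (Z)-3-(trimethylsilyloxy)pent-2-ene | C/C=C(/CC)O[Si](C)(C)C
A6 | alternative 2 | 3-(3-acetyl-4,6-diacetoxy-2-hydroxybenzyl)-6-ethyl-4-hydroxy-5-methyl-2H-pyran-2-one | CCc1oc(=O)c(Cc2c(OC(C)=O)cc(OC(C)=O)c(C(C)=O)c2O)c(O)c1C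
A7 | alternative 3 | 6-ethyl-2,2,5-trimethyl-4H-1,3-dioxin-4-one | CCC1=C(C)C(=O)OC(C)(C)O1
A8 | alternative 3 | 2-methyl-3-oxopent-1-en-1-one (acylketene) | CCC(=O)C(C)=C=O
A9 | alternative 3 | 1,1-dimethoxy-3-[2,4,6-tris(benzyloxy)phenyl]prop-1-ene | COC(OC)=CCc1c(OCc2ccccc2)cc(OCc2ccccc2)cc1OCc1ccccc1
A10 | alternative 3 | 6-ethyl-2-methoxy-5-methyl-3-[2,4,6-tris(benzyloxy)benzyl]-4H-pyran-4-one | CCc1oc(OC)c(Cc2c(OCc3ccccc3)cc(OCc3ccccc3)cc2OCc2ccccc2)c(=O)c1C
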